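**Retrosynthetic overview** (atom numbers are the azulene numbers of the target core: five-membered ring C1–C3, fusion carbons C3a and C8a, seven-membered ring C4–C8)
1. Endgame: the C4 vanillate and the C7 hydroxyl, cis and flanking C5=C6, arise together and regiodefined from a Pd(PPh3)4-catalysed 1,4-addition of a protected vanillic acid to the 6,7-epoxide of a 4,6-diene; the C3 carbinol comes from isopropyl addition to a C3 ketone.
2. That ketone is the deconjugated isomer of a cross-ring dienone whose only stereocentre, the quaternary C8a, then controls C3a, C3 and finally C6/C7/C4.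
3. Key disconnection: the C8a–C1 bond of the cyclopentane, opened as a retro-Nazarov to a monocyclic cycloheptadienyl vinyl ketone (enantioselective conrotatory 4π closure).
4. Enabling feature: the carbinol carbon C3 of the five-membered ring lies between the fusion carbon C3a and C2, so at the ketone level C8a=C3a–C3(=O)–C2=C1 is a divinyl ketone whose termini are the two atoms to be joined; the C5=C6 alkene of the seven-membered ring makes H-4 doubly allylic and steers the elimination.
5. Ring order: seven-membered ring first (ring-closing metathesis of an acetoacetate-derived diene), five-membered ring second (Nazarov).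

Key step: step 7

Remark: the same atom numbers are used for the corresponding atoms of the monocyclic precursors, and the antipode of the chiral acid in step 7 would be chosen by screening so that the S configuration at C8a results.

**Route**

Step 1
Reactants: 1 ethyl 2-acetylpent-4-enoate (ethyl 2-allylacetoacetate); 2 3-bromo-2-methylprop-1-ene
Product: 3 ethyl 6-methyl-3-oxo-2-(prop-2-en-1-yl)hept-6-enoate
Conditions: LiN(i-Pr)2 (2.2 equiv), THF, −78 to 0 °C; then 2, 0 °C
Reagents that add atoms: none
Why: γ-Alkylation of an acetoacetate dianion, which reacts at its more nucleophilic terminal carbon, so the methallyl unit is attached at the ketone methyl and the α-allyl group is untouched (the α-stereocentre is racemic and is lost in step 3).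

Step 2
Reactants: 3 ethyl 6-methyl-3-oxo-2-(prop-2-en-1-yl)hept-6-enoate
Product: 4 ethyl 4-methyl-7-oxocyclohept-3-ene-1-carboxylate
Conditions: second-generation Grubbs catalyst RuCl2(=CHPh)(PCy3)(H2IMes) (3 mol%), CH2Cl2 (0.01 M), 40 °C
Reagents that add atoms: none
Why: Ring-closing metathesis between a monosubstituted and a 1,1-disubstituted alkene is a standard entry to trisubstituted cycloheptenes, is driven by loss of ethylene and tolerates the β-keto ester.

Step 3
Reactants: 4 ethyl 4-methyl-7-oxocyclohept-3-ene-1-carboxylate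
Product: 5 ethyl 5-methyl-2-(trifluoromethanesulfonyloxy)cyclohepta-1,5-diene-1-carboxylate
Conditions: NaH, Et2O, 0 °C; then Tf2O, 0 °C
Reagents that add atoms: trifluoromethanesulfonic anhydride, O=S(=O)(OS(=O)(=O)C(F)(F)F)C(F)(F)F
Why: O-Sulfonylation of the sodium enolate of a cyclic β-keto ester should give the tetrasubstituted enol triflate, whose geometry is fixed by the ring.

Step 4
Reactants: 5 ethyl 5-methyl-2-(trifluoromethanesulfonyloxy)cyclohepta-1,5-diene-1-carboxylate
Product: 6 ethyl 2,5-dimethylcyclohepta-1,5-diene-1-carboxylate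
Conditions: MeMgBr, Fe(acac)3 (5 mol%), THF/NMP, −30 °C
Reagents that add atoms: methylmagnesium bromide, C[Mg]Br
Why: Iron-catalysed Kumada-type coupling of alkenyl triflates with alkyl Grignard reagents is fast at low temperature and tolerates the ester, so OTf is replaced by methyl without moving the ring alkenes.

Step 5
Reactants: 6 ethyl 2,5-dimethylcyclohepta-1,5-diene-1-carboxylate
Product: 7 N-methoxy-N,2,5-trimethylcyclohepta-1,5-diene-1-carboxamide
Conditions: MeNH(OMe)·HCl, i-PrMgCl, THF, −20 to 0 °C
Reagents that add atoms: N,O-dimethylhydroxylamine hydrochloride, CNOC.Cl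
Why: Weinreb amide formation through the magnesium amide generated in the flask converts hindered conjugated esters and prepares for a single Grignard addition.

Step 6
Reactants: 7 N-methoxy-N,2,5-trimethylcyclohepta-1,5-diene-1-carboxamide
Product: 8 1-(2,5-dimethylcyclohepta-1,5-dien-1-yl)prop-2-en-1-one
Conditions: CH2=CHMgBr, THF, −20 to 0 °C; inverse quench into cold 1 M HCl
Reagents that add atoms: vinylmagnesium bromide, C=C[Mg]Br
Why: Weinreb ketone synthesis, in which the chelated tetrahedral intermediate survives until the acidic quench, and the inverse quench keeps the liberated amine from adding to the new vinyl ketone.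

Step 7
Reactants: 8 1-(2,5-dimethylcyclohepta-1,5-dien-1-yl)prop-2-en-1-one
Product: 9 (8aS)-6,8a-dimethyl-1,7,8,8a-tetrahydroazulen-3(2H)-one
Conditions: chiral BINOL-derived imidodiphosphorimidate Brønsted acid (IDPi, 5 mol%), toluene, 0 °C to rt
Reagents that add atoms: none
Why: Proposed new method: an enantioselective Brønsted-acid-catalysed Nazarov cyclisation of a β,β-disubstituted cycloalkenyl vinyl ketone that creates a quaternary stereocentre, the closest known reaction types being the imidodiphosphorimidate-catalysed asymmetric Nazarov cyclisation of simple acyclic divinyl ketones and the achiral acid-mediated Nazarov cyclisation of 1-cycloalkenyl vinyl ketones. O-Protonation of 8 gives a 3-hydroxypentadienyl cation (C8a–C3a–C3–C2–C1) paired with the confined chiral anion, and thermal conrotatory 4π electrocyclisation joins C8a to C1. The cyclopentane is thereby closed in a formally 5-endo-trig sense, which is allowed because the closure is electrocyclic. The new quaternary stereocentre C8a is fixed by the sense of conrotation, which the chiral counter-anion must impose. The resulting 2-hydroxyallyl cation should lose the doubly allylic proton at C4, a regiochemistry secured by the ring C5=C6 alkene of 8, and the dienol then tautomerises to the conjugated dienone 9. The step needs face control at C8a and an elimination that outruns a 1,2-methyl shift from the new quaternary carbon, and both should be served by the tight ion pair with a basic, confined anion.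

Step 8
Reactants: 9 (8aS)-6,8a-dimethyl-1,7,8,8a-tetrahydroazulen-3(2H)-one
Product: 11 (3aR,8aR)-6,8a-dimethyl-1,2,8,8a-tetrahydroazulen-3(3aH)-one, via potassium trienolate 10 (not isolated)
Conditions: KOt-Bu (3 equiv), t-BuOH/THF, 0 °C, degassed; then inverse quench into AcOH/THF, −78 °C
Reagents that add atoms: none
Why: Deconjugation through the extended enolate: equilibrating deprotonation at the ε-methylene C7 should give the linear trienolate, and its kinetic protonation occurs at the α-carbon C3a from the face opposite the axial C8a methyl, setting the trans ring fusion and placing the diene at C4–C7.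

Step 9
Reactants: 11 (3aR,8aR)-6,8a-dimethyl-1,2,8,8a-tetrahydroazulen-3(3aH)-one
Product: 12 (3R,3aR,8aR)-6,8a-dimethyl-3-(propan-2-yl)-1,2,3,3a,8,8a-hexahydroazulen-3-ol
Conditions: i-PrMgCl, CeCl3 (anhydrous), THF, −78 °C; crude 11 used at once
Reagents that add atoms: isopropylmagnesium chloride, CC(C)[Mg]Cl
Why: Organocerium 1,2-addition suppresses enolisation of the very enolisable β,γ-unsaturated ketone, and attack on the face of H-3a, away from the angular methyl, should give the 3R carbinol with the hydroxyl cis to that methyl.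

Step 10
Reactants: 12 (3R,3aR,8aR)-6,8a-dimethyl-3-(propan-2-yl)-1,2,3,3a,8,8a-hexahydroazulen-3-ol
Product: 13 (3R,3aR,6R,7S,8aR)-6,7-epoxy-6,8a-dimethyl-3-(propan-2-yl)-1,2,3,3a,6,7,8,8a-octahydroazulen-3-ol
Conditions: mCPBA (1.05 equiv), NaHCO3, CH2Cl2, −20 °C; crude 13 used at once
Reagents that add atoms: 3-chloroperbenzoic acid, OOC(=O)c1cccc(Cl)c1
Why: Peracid epoxidation of a 1,3-diene prefers the more electron-rich trisubstituted C6=C7 bond and should occur on the face opposite the axial C8a methyl, while the bicarbonate buffer protects the acid-sensitive vinyl epoxide.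

Step 11
Reactants: 13 (3R,3aR,6R,7S,8aR)-6,7-epoxy-6,8a-dimethyl-3-(propan-2-yl)-1,2,3,3a,6,7,8,8a-octahydroazulen-3-ol; 14 4-acetoxy-3-methoxybenzoic acid
Product: 15 (3R,3aS,4S,7S,8aR)-3,7-dihydroxy-6,8a-dimethyl-3-(propan-2-yl)-1,2,3,3a,4,7,8,8a-octahydroazulen-4-yl 4-acetoxy-3-methoxybenzoate
Conditions: Pd(PPh3)4 (5 mol%), THF, 0 °C to rt
Reagents that add atoms: none
Why: Tsuji–Trost 1,4-opening of a diene monoepoxide, in which zerovalent palladium ionises the allylic C6–O bond with inversion and the carboxylate attacks the less hindered distal terminus C4 anti to palladium, so the C4 ester and the C7 hydroxyl end up cis and are differentiated in one operation.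

Step 12
Reactants: 15 (3R,3aS,4S,7S,8aR)-3,7-dihydroxy-6,8a-dimethyl-3-(propan-2-yl)-1,2,3,3a,4,7,8,8a-octahydroazulen-4-yl 4-acetoxy-3-methoxybenzoate
Product: 16 (3R,3aS,4S,7S,8aR)-3,7-dihydroxy-6,8a-dimethyl-3-(propan-2-yl)-1,2,3,3a,4,7,8,8a-octahydroazulen-4-yl 4-hydroxy-3-methoxybenzoate
Conditions: pyrrolidine, CH2Cl2, 0 °C
Reagents that add atoms: none
Why: Aminolysis should cleave the activated aryl acetate much faster than the hindered secondary benzoate, releasing the phenol of the target.

**Compound list**
1 | ethyl 2-acetylpent-4-enoate | CCOC(=O)C(CC=C)C(C)=O | starting material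
2 | 3-bromo-2-methylprop-1-ene | CC(=C)CBr | starting material
3 | ethyl 6-methyl-3-oxo-2-(prop-2-en-1-yl)hept-6-enoate | CCOC(=O)C(CC=C)C(=O)CCC(C)=C | intermediate
4 | ethyl 4-methyl-7-oxocyclohept-3-ene-1-carboxylate | CCOC(=O)C1CC=C(C)CCC1=O | intermediate
5 | ethyl 5-methyl-2-(trifluoromethanesulfonyloxy)cyclohepta-1,5-diene-1-carboxylate | CCOC(=O)C1=C(OS(=O)(=O)C(F)(F)F)CCC(C)=CC1 | intermediate
6 | ethyl 2,5-dimethylcyclohepta-1,5-diene-1-carboxylate | CCOC(=O)C1=C(C)CCC(C)=CC1 | intermediate
7 | N-methoxy-N,2,5-trimethylcyclohepta-1,5-diene-1-carboxamide | CON(C)C(=O)C1=C(C)CCC(C)=CC1 | intermediate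
8 | 1-(2,5-dimethylcyclohepta-1,5-dien-1-yl)prop-2-en-1-one | C=CC(=O)C1=C(C)CCC(C)=CC1 | intermediate
9 | (8aS)-6,8a-dimethyl-1,7,8,8a-tetrahydroazulen-3(2H)-one | O=C1CC[C@]2(C)CCC(C)=CC=C12 | intermediate
10 | potassium (8aR)-6,8a-dimethyl-1,2,8,8a-tetrahydroazulen-3-olate (trienolate, not isolated) | [K+].[O-]C1=C2C=CC(C)=CC[C@@]2(C)CC1 | intermediate
11 | (3aR,8aR)-6,8a-dimethyl-1,2,8,8a-tetrahydroazulen-3(3aH)-one | C1=CC(C)=CC[C@@]2(C)CCC(=O)[C@H]12 | intermediate
12 | (3R,3aR,8aR)-6,8a-dimethyl-3-(propan-2-yl)-1,2,3,3a,8,8a-hexahydroazulen-3-ol | C1=CC(C)=CC[C@@]2(C)CC[C@@](O)(C(C)C)[C@H]12 | intermediate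
13 | (3R,3aR,6R,7S,8aR)-6,7-epoxy-6,8a-dimethyl-3-(propan-2-yl)-1,2,3,3a,6,7,8,8a-octahydroazulen-3-ol | C1=C[C@@]4(C)O[C@H]4C[C@@]2(C)CC[C@@](O)(C(C)C)[C@H]12 | intermediate
14 | 4-acetoxy-3-methoxybenzoic acid | COc1cc(C(=O)O)ccc1OC(C)=O | starting material
15 | (3R,3aS,4S,7S,8aR)-3,7-dihydroxy-6,8a-dimethyl-3-(propan-2-yl)-1,2,3,3a,4,7,8,8a-octahydroazulen-4-yl 4-acetoxy-3-methoxybenzoate | COc1cc(C(=O)O[C@H]2C=C(C)[C@@H](O)C[C@@]3(C)CC[C@@](O)(C(C)C)[C@H]23)ccc1OC(C)=O | intermediate
16 | (3R,3aS,4S,7S,8aR)-3,7-dihydroxy-6,8a-dimethyl-3-(propan-2-yl)-1,2,3,3a,4,7,8,8a-octahydroazulen-4-yl 4-hydroxy-3-methoxybenzoate | COc1cc(C(=O)O[C@H]2C=C(C)[C@@H](O)C[C@@]3(C)CC[C@@](O)(C(C)C)[C@H]23)ccc1O | target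

**Step count and risks**

Total step count: 12. Longest linear sequence: 12 steps (1 to 16).

Steps most likely to fail:

Step 7 (Proposed new method). The sense of conrotation may be poorly controlled, so that the quaternary centre forms with low enantiomeric purity. The strong acid may also protonate the ring alkene, or a 1,2-methyl shift may precede elimination. Fallback with known chemistry, setting out from 8 and returning at 9: 8 would be cyclised with an achiral Lewis acid (BF3·OEt2, CH2Cl2, 0 °C), the classical Nazarov reaction of cycloalkenyl vinyl ketones, to give the racemic dienone F1. F1 would then be resolved kinetically with a ketoreductase chosen from a panel (NADPH, isopropanol recycling), as is practised for racemic bicyclic enones with an angular methyl group. Only the 8aR enantiomer should be reduced, to the allylic alcohol F2, which is separated. The untouched S ketone is 9 and continues with step 8.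

Step 8. Deprotonation may occur at C2 or at the C6 methyl instead of C7, protonation may take place on the wrong face, and the β,γ-unsaturated ketone may reconjugate during isolation. Fallback, setting out from 9 and returning at 11: 9 would be converted under equilibrating conditions (isopropenyl acetate, TsOH, reflux) into the linear trienyl acetate F3, which is isolable and fixes the enolate regiochemistry. Deconjugative reduction of F3 with NaBH4 in aqueous ethanol/THF at 0 °C would follow: the liberated trienolate is protonated at C3a and the β,γ-unsaturated ketone is reduced at once, before it can reconjugate, to the homoallylic alcohol F4. Oxidation of F4 with buffered Dess–Martin periodinane, which does not move the double bonds, would give 11 for step 9.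

Step 10. The peracid may attack the disubstituted C4=C5 bond, facial selectivity may be poor, or the vinyl epoxide may open or rearrange under traces of acid before it is used. Fallback, setting out from 12 and returning at 15: photo-oxygenation of 12 (O2, tetraphenylporphyrin, visible light, CH2Cl2, −20 °C) should add singlet oxygen across C4 and C7 of the cisoid diene, opposite the angular methyl, to give the endoperoxide F5. Thiourea in methanol would reduce the O–O bond to the cis-4,7-diol F6. The less hindered C7 hydroxyl would be silylated (TESCl, imidazole, −40 °C) to the silyl ether F7. The C4 hydroxyl would be acylated with 14 (EDC, DMAP) to the ester F8. HF·pyridine in THF would then remove the silyl group to give 15, which continues with step 12.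

Further compounds
F1 | step 7 | racemic 6,8a-dimethyl-1,7,8,8a-tetrahydroazulen-3(2H)-one | O=C1CCC2(C)CCC(C)=CC=C12
F2 | step 7 | (3R,8aR)-6,8a-dimethyl-1,2,3,7,8,8a-hexahydroazulen-3-ol | C12=CC=C(C)CC[C@]1(C)CC[C@H]2O
F3 | step 8 | (8aR)-6,8a-dimethyl-1,2,8,8a-tetrahydroazulen-3-yl acetate | CC(=O)OC1=C2C=CC(C)=CC[C@@]2(C)CC1
F4 | step 8 | (3S,3aR,8aR)-6,8a-dimethyl-1,2,3,3a,8,8a-hexahydroazulen-3-ol | C1=CC(C)=CC[C@@]2(C)CC[C@H](O)[C@H]12
F5 | step 10 | (3R,3aS,4S,7S,8aR)-4,7-epidioxy-6,8a-dimethyl-3-(propan-2-yl)-1,2,3,3a,4,7,8,8a-octahydroazulen-3-ol | O1[C@H]2C=C(C)[C@@H](O1)C[C@@]3(C)CC[C@@](O)(C(C)C)[C@H]23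
F6 | step 10 | (3R,3aS,4S,7S,8aR)-6,8a-dimethyl-3-(propan-2-yl)-1,2,3,3a,4,7,8,8a-octahydroazulene-3,4,7-triol | O[C@H]1C=C(C)[C@@H](O)C[C@@]2(C)CC[C@@](O)(C(C)C)[C@H]12
F7 | step 10 | (3R,3aS,4S,7S,8aR)-6,8a-dimethyl-3-(propan-2-yl)-7-(triethylsilyloxy)-1,2,3,3a,4,7,8,8a-octahydroazulene-3,4-diol | O[C@H]1C=C(C)[C@@H](O[Si](CC)(CC)CC)C[C@@]2(C)CC[C@@](O)(C(C)C)[C@H]12
F8 | step 10 | (3R,3aS,4S,7S,8aR)-3-hydroxy-6,8a-dimethyl-3-(propan-2-yl)-7-(triethylsilyloxy)-1,2,3,3a,4,7,8,8a-octahydroazulen-4-yl 4-acetoxy-3-methoxybenzoate | COc1cc(C(=O)O[C@H]2C=C(C)[C@@H](O[Si](CC)(CC)CC)C[C@@]3(C)CC[C@@](O)(C(C)C)[C@H]23)ccc1OC(C)=O
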